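Everything rests on opening ring A, the 2,4,6-trihydroxyphenyl end of rings A to K, at its C1–C2 bond. C1 of this phloroglucinol, flanked by the hydroxyls on C2 and C6, bears only the ether oxygen to ring B, so the six ring carbons are those of a methyl 3,5-dioxohexanoate holding the protected ring B aryloxy group at C6. One base-induced Claisen closure builds ring A around the crowded oxygen link to ring B, which enters as an unhindered alkyl aryl ether. Rings C to K then arrive as preformed iodo diaryl ether blocks through copper-mediated etherifications, and one hydrogenolysis removes all 28 benzyl groups.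

Key step: step 8

Assumption: the target is the achiral, fully phenolic undecamer as drawn; it has no stereocentre, so no step has to set configuration.

Design notes:
- Commercial resorcinol dibenzyl ether 1 is the single source of the benzylated rings B to K; its phenol 4 feeds ring B, the ring C, E, G and I blocks, and ring K.
- The cyclisation substrate keeps a methyl ester so that the methoxide base cannot exchange it.
- It is reached through a Weinreb amide, which makes the dianion acylation cleaner than with an ester.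
- Ring B carries only base-stable groups (benzyl, MOM).

Shorthand in the names of the oligomers:
- ArA = 2,4,6-tris(benzyloxy)phenyl (ring A).
- P = 3,5-bis(benzyloxy)benzene-1,4-diyl (rings B, D, F, H, J; O on C1 points to ring A, O on C4 to ring K).
- Q = 3,4,5-tris(benzyloxy)benzene-1,2-diyl (rings C, E, G, I; O on C1 points to ring A, O on C2 to ring K).

Step 1
Reactants: 1 1,3-bis(benzyloxy)benzene
Product: 4 2,6-bis(benzyloxy)phenol, via aryllithium 2 (not isolated), via lithium aryltrimethoxyborate 3 (not isolated)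
Conditions: nBuLi, THF, 0 °C; B(OMe)3, −78 °C → rt; AcOH, 30% H2O2, 0 °C → rt
Reagents that add atoms: hydrogen peroxide, OO (n-butyllithium, [Li]CCCC, supplies lithium to 2 only; trimethyl borate, COB(OC)OC, supplies boron and methoxy groups to 3 only)
Why: Directed ortho-metalation removes the C2 proton, which is acidified and chelated by both flanking benzyloxy oxygens and so reacts ahead of the benzylic CH2 groups, and borylation with oxidative boron-to-oxygen aryl migration then places the hindered phenol oxygen on that carbon.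

Step 2
Reactants: 4 2,6-bis(benzyloxy)phenol
Product: 5 2,6-bis(benzyloxy)-4-bromophenol
Conditions: NBS, MeCN, 0 °C
Reagents that add atoms: N-bromosuccinimide, O=C1CCC(=O)N1Br
Why: Electrophilic aromatic bromination goes para to the free hydroxyl, the strongest activator, whose ortho positions are both blocked.

Step 3
Reactants: 5 2,6-bis(benzyloxy)-4-bromophenol
Product: 6 1,3-bis(benzyloxy)-5-bromo-2-(methoxymethoxy)benzene
Conditions: NaH, DMF, 0 °C; MOMCl, 0 °C → rt
Reagents that add atoms: chloromethyl methyl ether, COCCl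
Why: Williamson-type O-alkylation of the sodium phenoxide with the reactive chloromethyl ether installs a base-stable, acid-labile acetal on the one oxygen that has to be freed later.

Step 4
Reactants: 6 1,3-bis(benzyloxy)-5-bromo-2-(methoxymethoxy)benzene
Product: 9 [3,5-bis(benzyloxy)-4-(methoxymethoxy)phenyl]boronic acid, via aryllithium 7 (not isolated), via lithium aryltriisopropoxyborate 8 (not isolated)
Conditions: nBuLi, THF, −78 °C; B(OiPr)3, −78 → 0 °C; 1 M HCl to pH 5, 0 °C
Reagents that add atoms: triisopropyl borate, CC(C)OB(OC(C)C)OC(C)C; water, O (n-butyllithium, [Li]CCCC, supplies lithium to 7 only)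
Why: Bromine–lithium exchange followed by borate trapping and mild hydrolysis is the standard arylboronic acid synthesis, and benzyl and MOM ethers tolerate butyllithium at −78 °C and brief dilute acid at 0 °C.

Step 5
Reactants: 9 [3,5-bis(benzyloxy)-4-(methoxymethoxy)phenyl]boronic acid
Product: 10 3,5-bis(benzyloxy)-4-(methoxymethoxy)phenol (ring B phenol)
Conditions: 30% H2O2, EtOH, rt
Reagents that add atoms: hydrogen peroxide, OO
Why: Oxidative ipso-hydroxylation of the arylboronic acid (1,2-aryl shift from boron to oxygen, then hydrolysis) should give the unhindered ring B phenol without touching the ethers.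

Step 6
Reactants: 10 3,5-bis(benzyloxy)-4-(methoxymethoxy)phenol; 11 2-chloro-N-methoxy-N-methylacetamide
Product: 12 2-[3,5-bis(benzyloxy)-4-(methoxymethoxy)phenoxy]-N-methoxy-N-methylacetamide
Conditions: K2CO3, NaI (cat.), acetone, reflux
Reagents that add atoms: none
Why: Williamson etherification (SN2 at the α-chloro amide, assisted by iodide) forms the future A–O–B ether as an unhindered alkyl aryl ether.

Step 7
Reactants: 12 2-[3,5-bis(benzyloxy)-4-(methoxymethoxy)phenoxy]-N-methoxy-N-methylacetamide; 13 methyl acetoacetate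
Product: 15 methyl 6-[3,5-bis(benzyloxy)-4-(methoxymethoxy)phenoxy]-3,5-dioxohexanoate, via dilithio methyl acetoacetate 14 (not isolated)
Conditions: 13 (2.2 equiv), LiN(iPr)2 (4.4 equiv), THF, 0 °C; then 12, −78 → 0 °C; AcOH
Reagents that add atoms: none
Why: Claisen-type γ-acylation of the acetoacetate dianion by a Weinreb amide proceeds through a chelated tetrahedral adduct that cannot over-react, and excess dianion compensates for any enolisation of 12.

Step 8
Reactants: 15 methyl 6-[3,5-bis(benzyloxy)-4-(methoxymethoxy)phenoxy]-3,5-dioxohexanoate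
Product: 16 2-[3,5-bis(benzyloxy)-4-(methoxymethoxy)phenoxy]benzene-1,3,5-triol
Conditions: NaOMe (5 equiv), diglyme–MeOH (20:1), 100 °C, argon, high dilution; then AcOH, 0 °C
Reagents that add atoms: none
Why: Excess methoxide converts 15 into its dienolate, and proton exchange makes available, in low concentration, the 4,6-dianion whose C6 carbanion (stabilised by the C5 carbonyl and made more acidic by the attached aryloxy oxygen) adds to the ester carbonyl C1; loss of methoxide gives the 2-aryloxycyclohexane-1,3,5-trione, which enolises to the aromatic triolate. The closest known reaction type is the base-induced intramolecular Claisen (Dieckmann-type) condensation that turns methyl 3,5-dioxohexanoate into phloroglucinol and 3,5,7-trioxo esters into acylphloroglucinols. Ring A closes in the 6-exo-trig mode, the ester C=O lying outside the new ring, and the only bond made is C6–C1 of the chain, which is C1–C2 of ring A. No stereocentre is formed. The selectivity needed is C-acylation at C6 rather than O-acylation by the C5 enolate oxygen to a 6-(aryloxymethyl)-4-hydroxypyran-2-one; it is secured because methoxide reopens that lactone whereas C–C closure ends irreversibly in the aromatic phloroglucinolate, and because C6 is the only carbon that can reach C1 through a six-membered transition state. Benzyl and MOM ethers and the alkyl aryl ether, which becomes the crowded A–O–B linkage, are inert to methoxide.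

Step 9
Reactants: 16 2-[3,5-bis(benzyloxy)-4-(methoxymethoxy)phenoxy]benzene-1,3,5-triol
Product: 18 1,3,5-tris(benzyloxy)-2-[3,5-bis(benzyloxy)-4-(methoxymethoxy)phenoxy]benzene, via ring A triacetate 17 (not isolated)
Conditions: Ac2O, pyridine, rt; evaporate; then NaH (7 equiv), BnCl (4 equiv), H2O (3 equiv), DMF, 0 °C → rt
Reagents that add atoms: benzyl chloride, ClCc1ccccc1 (acetic anhydride, CC(=O)OC(C)=O, supplies the acetyl groups of 17 only)
Why: Acetylation followed by one-flask deacetylation–Williamson benzylation releases each phenoxide slowly in the presence of benzyl chloride, which favours O- over C-benzylation of a phloroglucinol, and the MOM acetal is unaffected.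

Step 10
Reactants: 18 1,3,5-tris(benzyloxy)-2-[3,5-bis(benzyloxy)-4-(methoxymethoxy)phenoxy]benzene
Product: 19 2,6-bis(benzyloxy)-4-[2,4,6-tris(benzyloxy)phenoxy]phenol
Conditions: HCl (cat.), MeOH–THF, 50 °C
Reagents that add atoms: none
Why: Acid-catalysed acetal methanolysis removes the MOM group and passes it to methanol as dimethoxymethane, which keeps the oxocarbenium ion away from the electron-rich ring A, while benzyl ethers are stable.

Step 11
Reactants: 4 2,6-bis(benzyloxy)phenol; 20 benzyl bromide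
Product: 21 1,2,3-tris(benzyloxy)benzene
Conditions: K2CO3, DMF, 60 °C
Reagents that add atoms: none
Why: Williamson ether synthesis on the one free phenol of 4 gives the pyrogallol tribenzyl ether from which the ring C, E, G and I blocks are made.

Step 12
Reactants: 21 1,2,3-tris(benzyloxy)benzene
Product: 22 1,2,3-tris(benzyloxy)-4-bromobenzene
Conditions: NBS (1.0 equiv), MeCN, 0 °C → rt
Reagents that add atoms: N-bromosuccinimide, O=C1CCC(=O)N1Br
Why: Electrophilic aromatic bromination of a 1,2,3-trialkoxybenzene goes to C4, which is para to one outer benzyloxy group and ortho to the other, whereas C5 is para only to the twisted central one, and one equivalent of reagent limits dibromination.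

Step 13
Reactants: 22 1,2,3-tris(benzyloxy)-4-bromobenzene
Product: 25 2,3,4-tris(benzyloxy)phenol, via aryllithium 23 (not isolated), via lithium aryltrimethoxyborate 24 (not isolated)
Conditions: nBuLi, THF, −78 °C; B(OMe)3, −78 °C → rt; AcOH, 30% H2O2, 0 °C → rt
Reagents that add atoms: hydrogen peroxide, OO (n-butyllithium, [Li]CCCC, supplies lithium to 23 only; trimethyl borate, COB(OC)OC, supplies boron and methoxy groups to 24 only)
Why: Bromine–lithium exchange, which at −78 °C is faster than benzylic deprotonation, followed by borylation and oxidative boron-to-oxygen aryl migration puts the phenol oxygen exactly where the bromine sat.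

Step 14
Reactants: 25 2,3,4-tris(benzyloxy)phenol
Product: 26 2,3,4-tris(benzyloxy)-6-iodophenol
Conditions: I2, morpholine, CH2Cl2, 0 °C → rt
Reagents that add atoms: iodine, II
Why: Electrophilic aromatic iodination under amine-basic conditions is steered by the phenol(ate), whose para position is occupied and whose only free ortho position is C6.

Step 15
Reactants: 26 2,3,4-tris(benzyloxy)-6-iodophenol; 9 [3,5-bis(benzyloxy)-4-(methoxymethoxy)phenyl]boronic acid
Product: 27 1,2,3-tris(benzyloxy)-4-[3,5-bis(benzyloxy)-4-(methoxymethoxy)phenoxy]-5-iodobenzene (block I–Q–O–P–OMOM)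
Conditions: 9 (2 equiv), Cu(OAc)2 (50 mol%), pyridine, 4 Å molecular sieves, CH2Cl2, O2 (1 atm), rt
Reagents that add atoms: none
Why: Chan–Lam–Evans oxidative C–O coupling (aryl transfer from boron to a divalent copper phenoxide, oxidation to trivalent copper, reductive elimination) runs at room temperature without low-valent metal, so the C–I bond survives, and di-ortho-substituted phenols including ortho-iodophenols are established substrates.

Step 16
Reactants: 19 2,6-bis(benzyloxy)-4-[2,4,6-tris(benzyloxy)phenoxy]phenol; 27 block I–Q–O–P–OMOM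
Product: 28 ring A–D tetramer MOM ether, ArA–O–P–O–Q–O–P–OCH2OCH3
Conditions: CuI (20 mol%), picolinic acid (40 mol%), K3PO4, DMSO–dioxane, 90 °C, argon
Reagents that add atoms: none
Why: Ullmann-type diaryl ether synthesis with CuI and picolinic acid is established for 2,6-disubstituted phenols and ortho-substituted aryl iodides, and with one free OH in 19 and one C–I bond in 27 only one ether can form.

Step 17
Reactants: 28 ring A–D tetramer MOM ether
Product: 29 ring A–D tetramer phenol, ArA–O–P–O–Q–O–P–OH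
Conditions: HCl (cat.), MeOH–THF, 50 °C
Reagents that add atoms: none
Why: Acid-catalysed acetal methanolysis frees the ring D C4 hydroxyl selectively, benzyl and diaryl ethers being stable.

Step 18
Reactants: 29 ring A–D tetramer phenol; 27 block I–Q–O–P–OMOM
Product: 30 ring A–F hexamer MOM ether, ArA–O–[P–O–Q–O]2–P–OCH2OCH3
Conditions: CuI (20 mol%), picolinic acid (40 mol%), K3PO4, DMSO–dioxane, 90 °C, argon
Reagents that add atoms: none
Why: Ullmann-type diaryl ether synthesis between partners that are locally identical to those of step 16.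

Step 19
Reactants: 30 ring A–F hexamer MOM ether
Product: 31 ring A–F hexamer phenol, ArA–O–[P–O–Q–O]2–P–OH
Conditions: HCl (cat.), MeOH–THF, 50 °C
Reagents that add atoms: none
Why: Acid-catalysed acetal methanolysis as in step 17.

Step 20
Reactants: 31 ring A–F hexamer phenol; 27 block I–Q–O–P–OMOM
Product: 32 ring A–H octamer MOM ether, ArA–O–[P–O–Q–O]3–P–OCH2OCH3
Conditions: CuI (20 mol%), picolinic acid (40 mol%), K3PO4, DMSO–dioxane, 90 °C, argon
Reagents that add atoms: none
Why: Ullmann-type diaryl ether synthesis as in step 16.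

Step 21
Reactants: 32 ring A–H octamer MOM ether
Product: 33 ring A–H octamer phenol, ArA–O–[P–O–Q–O]3–P–OH
Conditions: HCl (cat.), MeOH–THF, 50 °C
Reagents that add atoms: none
Why: Acid-catalysed acetal methanolysis as in step 17.

Step 22
Reactants: 5 2,6-bis(benzyloxy)-4-bromophenol; 20 benzyl bromide
Product: 34 1,2,3-tris(benzyloxy)-5-bromobenzene
Conditions: K2CO3, DMF, 60 °C
Reagents that add atoms: none
Why: Williamson ether synthesis on the remaining phenol gives the ring K precursor from an intermediate already in hand.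

Step 23
Reactants: 34 1,2,3-tris(benzyloxy)-5-bromobenzene
Product: 37 [3,4,5-tris(benzyloxy)phenyl]boronic acid, via aryllithium 35 (not isolated), via lithium aryltriisopropoxyborate 36 (not isolated)
Conditions: nBuLi, THF, −78 °C; B(OiPr)3, −78 → 0 °C; 1 M HCl, 0 °C
Reagents that add atoms: triisopropyl borate, CC(C)OB(OC(C)C)OC(C)C; water, O (n-butyllithium, [Li]CCCC, supplies lithium to 35 only)
Why: Bromine–lithium exchange, borate trapping and hydrolysis as in step 4.

Step 24
Reactants: 27 block I–Q–O–P–OMOM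
Product: 38 2,6-bis(benzyloxy)-4-[2,3,4-tris(benzyloxy)-6-iodophenoxy]phenol
Conditions: HCl (cat.), MeOH–THF, 50 °C
Reagents that add atoms: none
Why: Acid-catalysed acetal methanolysis removes the MOM group, and the aryl iodide and benzyl ethers are inert to dilute acid.

Step 25
Reactants: 38 2,6-bis(benzyloxy)-4-[2,3,4-tris(benzyloxy)-6-iodophenoxy]phenol; 37 [3,4,5-tris(benzyloxy)phenyl]boronic acid
Product: 39 1,2,3-tris(benzyloxy)-4-{3,5-bis(benzyloxy)-4-[3,4,5-tris(benzyloxy)phenoxy]phenoxy}-5-iodobenzene (ring I–J–K trimer iodide)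
Conditions: 37 (2 equiv), Cu(OAc)2 (50 mol%), pyridine, 4 Å molecular sieves, CH2Cl2, O2 (1 atm), rt
Reagents that add atoms: none
Why: Chan–Lam–Evans oxidative C–O coupling of a 2,6-dialkoxyphenol with an unhindered arylboronic acid forms the J–O–K ether and leaves the C–I bond for the last fragment union.

Step 26
Reactants: 33 ring A–H octamer phenol; 39 ring I–J–K trimer iodide
Product: 40 per-O-benzyl undecamer, ArA–O–[P–O–Q–O]4–P–O–C6H2(OBn)3-3,4,5
Conditions: CuI (20 mol%), picolinic acid (40 mol%), K3PO4, DMSO–dioxane, 90 °C, argon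
Reagents that add atoms: none
Why: Ullmann-type diaryl ether synthesis as in step 16 joins the two halves through the H–O–I ether and completes the eleven-ring chain.

Step 27
Reactants: 40 per-O-benzyl undecamer
Product: 41 CNP0245174.0
Conditions: H2 (4 bar), Pd(OH)2/C, THF–MeOH, rt; filtration under argon
Reagents that add atoms: none
Why: Catalytic hydrogenolysis cleaves all 28 benzyl aryl ethers in one operation, while the diaryl ether bonds and the arene rings are inert under these mild conditions.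

**Compound list**

1 | 1,3-bis(benzyloxy)benzene (resorcinol dibenzyl ether) | c1cc(OCc2ccccc2)cc(OCc2ccccc2)c1 | starting material
2 | [2,6-bis(benzyloxy)phenyl]lithium (not isolated) | [Li]c1c(OCc2ccccc2)cccc1OCc1ccccc1 | intermediate
3 | lithium [2,6-bis(benzyloxy)phenyl]trimethoxyborate (not isolated) | [Li+].CO[B-](OC)(OC)c1c(OCc2ccccc2)cccc1OCc1ccccc1 | intermediate
4 | 2,6-bis(benzyloxy)phenol | Oc1c(OCc2ccccc2)cccc1OCc1ccccc1 | intermediate
5 | 2,6-bis(benzyloxy)-4-bromophenol | Oc1c(OCc2ccccc2)cc(Br)cc1OCc1ccccc1 | intermediate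
6 | 1,3-bis(benzyloxy)-5-bromo-2-(methoxymethoxy)benzene | COCOc1c(OCc2ccccc2)cc(Br)cc1OCc1ccccc1 | intermediate
7 | [3,5-bis(benzyloxy)-4-(methoxymethoxy)phenyl]lithium (not isolated) | COCOc1c(OCc2ccccc2)cc([Li])cc1OCc1ccccc1 | intermediate
8 | lithium [3,5-bis(benzyloxy)-4-(methoxymethoxy)phenyl]tri(propan-2-yloxy)borate (not isolated) | [Li+].CC(C)O[B-](OC(C)C)(OC(C)C)c1cc(OCc2ccccc2)c(OCOC)c(OCc2ccccc2)c1 | intermediate
9 | [3,5-bis(benzyloxy)-4-(methoxymethoxy)phenyl]boronic acid | OB(O)c1cc(OCc2ccccc2)c(OCOC)c(OCc2ccccc2)c1 | intermediate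
10 | 3,5-bis(benzyloxy)-4-(methoxymethoxy)phenol | Oc1cc(OCc2ccccc2)c(OCOC)c(OCc2ccccc2)c1 | intermediate
11 | 2-chloro-N-methoxy-N-methylacetamide | CON(C)C(=O)CCl | starting material
12 | 2-[3,5-bis(benzyloxy)-4-(methoxymethoxy)phenoxy]-N-methoxy-N-methylacetamide | CON(C)C(=O)COc1cc(OCc2ccccc2)c(OCOC)c(OCc2ccccc2)c1 | intermediate
13 | methyl acetoacetate | CC(=O)CC(=O)OC | starting material
14 | dilithium salt of the methyl acetoacetate 2,4-dianion (not isolated) | [Li+].[Li+].[CH2-]C(=O)[CH-]C(=O)OC | intermediate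
15 | methyl 6-[3,5-bis(benzyloxy)-4-(methoxymethoxy)phenoxy]-3,5-dioxohexanoate | COC(=O)CC(=O)CC(=O)COc1cc(OCc2ccccc2)c(OCOC)c(OCc2ccccc2)c1 | intermediate
16 | 2-[3,5-bis(benzyloxy)-4-(methoxymethoxy)phenoxy]benzene-1,3,5-triol | Oc1cc(O)c(Oc2cc(OCc3ccccc3)c(OCOC)c(OCc3ccccc3)c2)c(O)c1 | intermediate
17 | 2-[3,5-bis(benzyloxy)-4-(methoxymethoxy)phenoxy]benzene-1,3,5-triyl triacetate (not isolated) | CC(=O)Oc1cc(OC(C)=O)c(Oc2cc(OCc3ccccc3)c(OCOC)c(OCc3ccccc3)c2)c(OC(C)=O)c1 | intermediate
18 | 1,3,5-tris(benzyloxy)-2-[3,5-bis(benzyloxy)-4-(methoxymethoxy)phenoxy]benzene | c1(OCc2ccccc2)cc(OCc2ccccc2)cc(OCc2ccccc2)c1Oc1cc(OCc2ccccc2)c(c(OCc2ccccc2)c1)OCOC | intermediate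
19 | 2,6-bis(benzyloxy)-4-[2,4,6-tris(benzyloxy)phenoxy]phenol | c1(OCc2ccccc2)cc(OCc2ccccc2)cc(OCc2ccccc2)c1Oc1cc(OCc2ccccc2)c(c(OCc2ccccc2)c1)O | intermediate
20 | benzyl bromide | BrCc1ccccc1 | starting material
21 | 1,2,3-tris(benzyloxy)benzene | c1cc(OCc2ccccc2)c(OCc2ccccc2)c(OCc2ccccc2)c1 | intermediate
22 | 1,2,3-tris(benzyloxy)-4-bromobenzene | Brc1ccc(OCc2ccccc2)c(OCc2ccccc2)c1OCc1ccccc1 | intermediate
23 | [2,3,4-tris(benzyloxy)phenyl]lithium (not isolated) | [Li]c1ccc(OCc2ccccc2)c(OCc2ccccc2)c1OCc1ccccc1 | intermediate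
24 | lithium [2,3,4-tris(benzyloxy)phenyl]trimethoxyborate (not isolated) | [Li+].CO[B-](OC)(OC)c1ccc(OCc2ccccc2)c(OCc2ccccc2)c1OCc1ccccc1 | intermediate
25 | 2,3,4-tris(benzyloxy)phenol | Oc1ccc(OCc2ccccc2)c(OCc2ccccc2)c1OCc1ccccc1 | intermediate
26 | 2,3,4-tris(benzyloxy)-6-iodophenol | Oc1c(I)cc(OCc2ccccc2)c(OCc2ccccc2)c1OCc1ccccc1 | intermediate
27 | 1,2,3-tris(benzyloxy)-4-[3,5-bis(benzyloxy)-4-(methoxymethoxy)phenoxy]-5-iodobenzene | Ic1cc(OCc2ccccc2)c(OCc2ccccc2)c(OCc2ccccc2)c1Oc1cc(OCc2ccccc2)c(c(OCc2ccccc2)c1)OCOC | intermediate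
28 | ring A–D tetramer MOM ether, ArA–O–P–O–Q–O–P–OCH2OCH3 | c1(OCc2ccccc2)cc(OCc2ccccc2)cc(OCc2ccccc2)c1Oc1cc(OCc2ccccc2)c(c(OCc2ccccc2)c1)Oc1cc(OCc2ccccc2)c(OCc2ccccc2)c(OCc2ccccc2)c1Oc1cc(OCc2ccccc2)c(c(OCc2ccccc2)c1)OCOC | intermediate
29 | ring A–D tetramer phenol, ArA–O–P–O–Q–O–P–OH | c1(OCc2ccccc2)cc(OCc2ccccc2)cc(OCc2ccccc2)c1Oc1cc(OCc2ccccc2)c(c(OCc2ccccc2)c1)Oc1cc(OCc2ccccc2)c(OCc2ccccc2)c(OCc2ccccc2)c1Oc1cc(OCc2ccccc2)c(c(OCc2ccccc2)c1)O | intermediate
30 | ring A–F hexamer MOM ether, ArA–O–[P–O–Q–O]2–P–OCH2OCH3 | c1(OCc2ccccc2)cc(OCc2ccccc2)cc(OCc2ccccc2)c1Oc1cc(OCc2ccccc2)c(c(OCc2ccccc2)c1)Oc1cc(OCc2ccccc2)c(OCc2ccccc2)c(OCc2ccccc2)c1Oc1cc(OCc2ccccc2)c(c(OCc2ccccc2)c1)Oc1cc(OCc2ccccc2)c(OCc2ccccc2)c(OCc2ccccc2)c1Oc1cc(OCc2ccccc2)c(c(OCc2ccccc2)c1)OCOC | intermediate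
31 | ring A–F hexamer phenol, ArA–O–[P–O–Q–O]2–P–OH | c1(OCc2ccccc2)cc(OCc2ccccc2)cc(OCc2ccccc2)c1Oc1cc(OCc2ccccc2)c(c(OCc2ccccc2)c1)Oc1cc(OCc2ccccc2)c(OCc2ccccc2)c(OCc2ccccc2)c1Oc1cc(OCc2ccccc2)c(c(OCc2ccccc2)c1)Oc1cc(OCc2ccccc2)c(OCc2ccccc2)c(OCc2ccccc2)c1Oc1cc(OCc2ccccc2)c(c(OCc2ccccc2)c1)O | intermediate
32 | ring A–H octamer MOM ether, ArA–O–[P–O–Q–O]3–P–OCH2OCH3 | c1(OCc2ccccc2)cc(OCc2ccccc2)cc(OCc2ccccc2)c1Oc1cc(OCc2ccccc2)c(c(OCc2ccccc2)c1)Oc1cc(OCc2ccccc2)c(OCc2ccccc2)c(OCc2ccccc2)c1Oc1cc(OCc2ccccc2)c(c(OCc2ccccc2)c1)Oc1cc(OCc2ccccc2)c(OCc2ccccc2)c(OCc2ccccc2)c1Oc1cc(OCc2ccccc2)c(c(OCc2ccccc2)c1)Oc1cc(OCc2ccccc2)c(OCc2ccccc2)c(OCc2ccccc2)c1Oc1cc(OCc2ccccc2)c(c(OCc2ccccc2)c1)OCOC | intermediate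
33 | ring A–H octamer phenol, ArA–O–[P–O–Q–O]3–P–OH | c1(OCc2ccccc2)cc(OCc2ccccc2)cc(OCc2ccccc2)c1Oc1cc(OCc2ccccc2)c(c(OCc2ccccc2)c1)Oc1cc(OCc2ccccc2)c(OCc2ccccc2)c(OCc2ccccc2)c1Oc1cc(OCc2ccccc2)c(c(OCc2ccccc2)c1)Oc1cc(OCc2ccccc2)c(OCc2ccccc2)c(OCc2ccccc2)c1Oc1cc(OCc2ccccc2)c(c(OCc2ccccc2)c1)Oc1cc(OCc2ccccc2)c(OCc2ccccc2)c(OCc2ccccc2)c1Oc1cc(OCc2ccccc2)c(c(OCc2ccccc2)c1)O | intermediate
34 | 1,2,3-tris(benzyloxy)-5-bromobenzene | Brc1cc(OCc2ccccc2)c(OCc2ccccc2)c(OCc2ccccc2)c1 | intermediate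
35 | [3,4,5-tris(benzyloxy)phenyl]lithium (not isolated) | [Li]c1cc(OCc2ccccc2)c(OCc2ccccc2)c(OCc2ccccc2)c1 | intermediate
36 | lithium [3,4,5-tris(benzyloxy)phenyl]tri(propan-2-yloxy)borate (not isolated) | [Li+].CC(C)O[B-](OC(C)C)(OC(C)C)c1cc(OCc2ccccc2)c(OCc2ccccc2)c(OCc2ccccc2)c1 | intermediate
37 | [3,4,5-tris(benzyloxy)phenyl]boronic acid | OB(O)c1cc(OCc2ccccc2)c(OCc2ccccc2)c(OCc2ccccc2)c1 | intermediate
38 | 2,6-bis(benzyloxy)-4-[2,3,4-tris(benzyloxy)-6-iodophenoxy]phenol | Ic1cc(OCc2ccccc2)c(OCc2ccccc2)c(OCc2ccccc2)c1Oc1cc(OCc2ccccc2)c(c(OCc2ccccc2)c1)O | intermediate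
39 | 1,2,3-tris(benzyloxy)-4-{3,5-bis(benzyloxy)-4-[3,4,5-tris(benzyloxy)phenoxy]phenoxy}-5-iodobenzene | Ic1cc(OCc2ccccc2)c(OCc2ccccc2)c(OCc2ccccc2)c1Oc1cc(OCc2ccccc2)c(c(OCc2ccccc2)c1)Oc1cc(OCc2ccccc2)c(OCc2ccccc2)c(OCc2ccccc2)c1 | intermediate
40 | per-O-benzyl undecamer (28 benzyl ethers), ArA–O–[P–O–Q–O]4–P–O–C6H2(OBn)3-3,4,5 | c1(OCc2ccccc2)cc(OCc2ccccc2)cc(OCc2ccccc2)c1Oc1cc(OCc2ccccc2)c(c(OCc2ccccc2)c1)Oc1cc(OCc2ccccc2)c(OCc2ccccc2)c(OCc2ccccc2)c1Oc1cc(OCc2ccccc2)c(c(OCc2ccccc2)c1)Oc1cc(OCc2ccccc2)c(OCc2ccccc2)c(OCc2ccccc2)c1Oc1cc(OCc2ccccc2)c(c(OCc2ccccc2)c1)Oc1cc(OCc2ccccc2)c(OCc2ccccc2)c(OCc2ccccc2)c1Oc1cc(OCc2ccccc2)c(c(OCc2ccccc2)c1)Oc1cc(OCc2ccccc2)c(OCc2ccccc2)c(OCc2ccccc2)c1Oc1cc(OCc2ccccc2)c(c(OCc2ccccc2)c1)Oc1cc(OCc2ccccc2)c(OCc2ccccc2)c(OCc2ccccc2)c1 | intermediate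
41 | CNP0245174.0 (free undecamer, rings A–K, 28 OH) | Oc1cc(O)c(Oc2cc(O)c(Oc3cc(O)c(O)c(O)c3Oc3cc(O)c(Oc4cc(O)c(O)c(O)c4Oc4cc(O)c(Oc5cc(O)c(O)c(O)c5Oc5cc(O)c(Oc6cc(O)c(O)c(O)c6Oc6cc(O)c(Oc7cc(O)c(O)c(O)c7)c(O)c6)c(O)c5)c(O)c4)c(O)c3)c(O)c2)c(O)c1 | target

**Step count and risk**

Total step count: 27. Longest linear sequence: 18 steps (steps 1–10, 16–21, 26, 27).

Steps most likely to fail:

1. Step 8. O-acylation by the C5 enolate oxygen may outrun C-acylation without the lactone being reopened fast enough, or methoxide may cleave the 1,3-diketone before ring closure. The fallback buys ring A instead of building it; it sets out from boronic acid 9 and comes back at 18. Commercial 1,3,5-tris(benzyloxy)benzene is formylated under Vilsmeier–Haack conditions (POCl3, DMF, 0 °C → rt; aqueous NaOAc) to 2,4,6-tris(benzyloxy)benzaldehyde F1. Dakin oxidation (mCPBA, CH2Cl2; then K2CO3, MeOH) through 2,4,6-tris(benzyloxy)phenyl formate F2 should give 2,4,6-tris(benzyloxy)phenol F3. Chan–Lam–Evans coupling of F3 with 9 under the conditions of step 25 then forms the A–O–B ether and gives 18, so that steps 5–9 are bypassed.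

2. Step 16 (the same reaction type recurs in steps 18, 20 and 26). Aryl transfer at copper between two ortho-crowded, electron-rich partners may be too slow, so that protodeiodination of the block and oxidative loss of the phenoxide take over. The fallback reverses the polarity of the block; it sets out from 27 and comes back at 28. Iodine–magnesium exchange (iPrMgCl·LiCl, THF, −20 °C) gives the arylmagnesium chloride F4, trimethyl borate converts it into the magnesium aryltrimethoxyborate F5, and dilute acid liberates {3,4,5-tris(benzyloxy)-2-[3,5-bis(benzyloxy)-4-(methoxymethoxy)phenoxy]phenyl}boronic acid F6. Oxidative Chan–Lam–Evans coupling of F6 with phenol 19 (Cu(OAc)2, pyridine, 4 Å molecular sieves, CH2Cl2, O2, rt) should then give 28 without any aryl halide activation.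

3. Step 15. Ligand exchange and aryl transfer at copper may be slow for the di-ortho-substituted iodophenol, so that protodeboronation and hydroxylation of the boronic acid consume it. The fallback is an Ullmann union with the halogens exchanged, followed by a halide swap; it sets out from 25 and from aryllithium 7 and comes back at 27. Amine-catalysed ortho-bromination of 25 (NBS, iPr2NH cat., CH2Cl2) gives 6-bromo-2,3,4-tris(benzyloxy)phenol F7. Quenching 7 with I2 instead of the borate gives 1,3-bis(benzyloxy)-5-iodo-2-(methoxymethoxy)benzene F8. Ullmann coupling of F7 with F8 (CuI, picolinic acid, K3PO4, DMSO, 80 °C) should engage the unhindered C–I bond in preference to the flanked C–Br bond and give 1,2,3-tris(benzyloxy)-4-[3,5-bis(benzyloxy)-4-(methoxymethoxy)phenoxy]-5-bromobenzene F9. An aromatic Finkelstein exchange (CuI, NaI, N,N'-dimethylethane-1,2-diamine, dioxane, 110 °C) then converts F9 into 27.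

Further compounds
F1 | step 8 | 2,4,6-tris(benzyloxy)benzaldehyde | O=Cc1c(OCc2ccccc2)cc(OCc2ccccc2)cc1OCc1ccccc1
F2 | step 8 | 2,4,6-tris(benzyloxy)phenyl formate | O=COc1c(OCc2ccccc2)cc(OCc2ccccc2)cc1OCc1ccccc1
F3 | step 8 | 2,4,6-tris(benzyloxy)phenol | Oc1c(OCc2ccccc2)cc(OCc2ccccc2)cc1OCc1ccccc1
F4 | step 16 | {3,4,5-tris(benzyloxy)-2-[3,5-bis(benzyloxy)-4-(methoxymethoxy)phenoxy]phenyl}magnesium chloride | Cl[Mg]c1cc(OCc2ccccc2)c(OCc2ccccc2)c(OCc2ccccc2)c1Oc1cc(OCc2ccccc2)c(c(OCc2ccccc2)c1)OCOC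
F5 | step 16 | chloromagnesium {3,4,5-tris(benzyloxy)-2-[3,5-bis(benzyloxy)-4-(methoxymethoxy)phenoxy]phenyl}trimethoxyborate | [Mg+]Cl.CO[B-](OC)(OC)c1cc(OCc2ccccc2)c(OCc2ccccc2)c(OCc2ccccc2)c1Oc1cc(OCc2ccccc2)c(c(OCc2ccccc2)c1)OCOC
F6 | step 16 | {3,4,5-tris(benzyloxy)-2-[3,5-bis(benzyloxy)-4-(methoxymethoxy)phenoxy]phenyl}boronic acid | OB(O)c1cc(OCc2ccccc2)c(OCc2ccccc2)c(OCc2ccccc2)c1Oc1cc(OCc2ccccc2)c(c(OCc2ccccc2)c1)OCOC
F7 | step 15 | 6-bromo-2,3,4-tris(benzyloxy)phenol | Oc1c(Br)cc(OCc2ccccc2)c(OCc2ccccc2)c1OCc1ccccc1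
F8 | step 15 | 1,3-bis(benzyloxy)-5-iodo-2-(methoxymethoxy)benzene | COCOc1c(OCc2ccccc2)cc(I)cc1OCc1ccccc1
F9 | step 15 | 1,2,3-tris(benzyloxy)-4-[3,5-bis(benzyloxy)-4-(methoxymethoxy)phenoxy]-5-bromobenzene | Brc1cc(OCc2ccccc2)c(OCc2ccccc2)c(OCc2ccccc2)c1Oc1cc(OCc2ccccc2)c(c(OCc2ccccc2)c1)OCOC
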